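The constants used here were set for the occasion; what happens was integrated by code.

Late in this flask no step of the scheme takes product away, so the yield at 12 s is the sum of what the direct route drew from substrate.

substrate 0.80 M; gas 200 mM (held); time 12 s

    substrate + reagent → intermediate A (k1 = 0.23 /M/s)
    substrate → product (k2 = 0.20 /s)
    substrate → intermediate B (k3 = 1.7 /s)
    reagent + intermediate A ⇌ intermediate C (K4 = 23 /M, k4 = 0.21 /M/s)
    intermediate B ⇌ intermediate D (K5 = 0.34, k5 = 0.79 /s)
    reagent + intermediate B ⇌ intermediate E (K6 = 10 /M, k6 = 0.71 /M/s)
    gas ⇌ reagent, rate k7*(csat - [reagent]) (k7 = 0.17 /s, csat = 200 mM)

- product at 12 s, in percent of the substrate charged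
- concentration of reagent in solution at 12 s, in percent of saturation

- at the start none of reagent is dissolved
- run time (flask): 12 s

How soon does substrate leave? Transfer by itself closes half of the gap between reagent and saturation in 4.08 s. The two first-order exits of substrate together run at 1.90 /s, a half-life of 0.365 s, which is shorter than that transfer time.

What share becomes product? The rate constant of the direct route over the sum of both exits, 0.20 /s over 0.20 /s plus 1.7 /s, is 10.5%; call this φ, the branching share, or selectivity.

How large is the correction? Reagent opens a third exit. Even at saturation that exit runs at 0.0460 /s, far slower than the other two together, and it lowers the share by 0.25 percentage points. Since reagent starts at zero, I commit to φ.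

What does reagent do? Uptake with no consumption gives 87.0% of saturation at 12 s. But intermediate B relaxes with intermediate D within 0.223 s, shorter than the run, and B held at its share of the pool takes reagent at 0.379 /s, faster than the transfer coefficient 0.17 /s. Setting transfer against that uptake, with the pool held at its starting size, gives 31.0%, so I expect a value between these two estimates.

The forecast gives 10.5% and 47%, a single reagent figure where I gave a range, with uptake “partly eaten by the large B/D pool forming E”.

The simulation gives 10.5% and 47.3%. In this flask the two exits ran first: half the turnover to intermediate B was done by 0.365 s, and at 1.20 s substrate stood at 10.2% and product at 9.44%. With substrate at 0% by 6.00 s, product stayed at 10.5% while gas uptake, half done by 5.19 s, ran alongside the conversion of B into intermediate E, which reached 22.4% at 12.0 s. The yield matches φ, 10.5%, to the digits shown. In the flask left until 20 s, product reads 10.5%, φ to two digits, while intermediate E has grown to 34.1%.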